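At 17 min the noon readings left 0.0349 M of the E charged, the limiting reagent, not turned to Z, and the winter run is that noon charge at half the strength. So I took as the zero of my scale a flask of first-order steps, in which dilution leaves the share turned at each time unchanged.

| flask | E | Q | Z | time |
|---|---|---|---|---|
| noon | 0.300 M | 0.600 M |  |  |
| midnight | 0.300 M | 0.300 M |  |  |
| dawn | 0.450 M | 0.600 M |  |  |
| autumn | 0.300 M | 0.600 M | 0.150 M |  |
| winter | 0.150 M | 0.300 M |  | 17 min |

- noon run (time / min: [Z] / M): 0.61: 0.0064; 1.8: 0.0286; 3.5: 0.0755; 5.6: 0.1191; 8.0: 0.1788; 11: 0.2181; 14: 0.2451; 17: 0.2651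
- midnight run (time / min: [Z] / M): 0.61: 0.0026; 1.8: 0.0209; 3.5: 0.0577; 5.6: 0.1022; 8.0: 0.1498; 11: 0.1891; 14: 0.2178; 17: 0.2338
- dawn run (time / min: [Z] / M): 0.61: 0.0053; 1.8: 0.0351; 3.5: 0.1058; 5.6: 0.1789; 8.0: 0.2488; 11: 0.3086; 14: 0.3547; 17: 0.3797
- autumn run (time / min: [Z] / M): 0.61: 0.1550; 1.8: 0.1787; 3.5: 0.2233; 5.6: 0.2767; 8.0: 0.3276; 11: 0.3672; 14: 0.3968; 17: 0.4119

(readings scatter by 0.002 M)

- Overall: E + Q -> Z.
- Constant volume, constant temperature.
- Bound and free are read together.
- "The second partner" is Q.
- An order is taken over about fifteen percent of the charge, up and down.

- the exponent of [E] in the starting rate at the charge of the noon run (at the point where two percent of the E have become Z) (one fixed amount of Z, the same in the runs compared)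
- the exponent of [Q] in the starting rate at the charge of the noon run (at the point where two percent of the E have become Z)
- Z in the winter run at 17 min, as a share of the E charged

In the autumn run, less its added Z, I read 0.178 M at 8.0 min, against 0.1788 M in the noon run, a gap smaller than the scatter of 0.002 M. So I compared the runs by time. The noon run reached half its E at 6.84 min, and the dawn run reached half of its own at 7.18 min. The midnight run, with its Q halved, stood at half at 8.0 min, which stretched the noon time by 1.17. But the dawn run, with more E, took 1.05 times as long as the noon run for half of its own E, so I reckoned on a shorter time for less E. Scaling both effects to the winter charge gave 1.08, the clock factor: the time a flask needs for a given share of its E, divided by the time the noon run needs for that share. So the winter run at 17 min should stand where the noon run stood at 15.8 min, and between the noon readings that is 85.7%.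

The forecast gave 83% (78% to 88%), lower than my figure. It put the exponents at 0.4 for [E] (0.15 to 0.65) and 0.55 for [Q] (0.35 to 0.85), and said: “That predicts orders near one half”.

The simulation gave 0.57 for [E], 0.21 for [Q], and 85.9% in the winter run.

    E ⇌ G + J (0.2172 min⁻¹, 0.2298 M⁻¹ min⁻¹)
    G + Q → Z (7.320 M⁻¹ min⁻¹)
    2 Q ⇌ Q2, settled at all times (72.50 M⁻¹)
    E + Q ⇌ EQ, settled at all times (3.300 M⁻¹)

The clock factor was 1.08 for the winter charge and 1.17 for the midnight charge, both reckoned at half of the E. Carried to a quarter of the E charged, 1.17 turns the noon time of 3.63 min into 4.25 min, and the simulation gives the midnight run 4.29 min. At the early point asked about, the midnight run made Z at 0.85 of the noon rate, with half the Q. At the noon charge the exponent of [Q] stands at 0.21 because two Q join to Q2, and without that joining it comes to −0.18.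

The numbers in the tables stem from a simulated flask from invented constants; scatter was added.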